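**Plan**

1. Numbering: ring A = C1 (CO2Me), C2 (ether O), C3 (OMe), C4 (Cl), C5 (OH), C6 (H); ring B = C1' (ether O), C2' (H), C3' (CH3), C4' (H), C5' (OH), C6' (CO2H). Retrosynthesis: with both phenols and the acid masked as benzyl groups, ring B is cut at C1'–C6' and C2'–C3', leaving the O–C≡CH ether of ring A and a 2-pyrone.
2. Enabling feature: ring B is a 6-hydroxy-4-methylsalicylate whose ether oxygen on C1' lies ortho to the C6' carboxyl. C3'–C6' with their CH3, O and CO2R groups map onto C6–C3 of a 3-alkoxycarbonyl-4-alkoxy-6-methyl-2-pyrone, and C1'/C2' onto an oxygen-substituted alkyne, with CO2 as the only by-product.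
3. Forward, ring A first: a Sandmeyer reaction fixes Cl at C4, copper-catalysed hydroxylation and an Elbs oxidation bring in O5 and O2, selective benzylation leaves only the hindered C2 phenol free, and this is vinylated and taken to the ethynyl ether.
4. The pyrone comes in two steps from dibenzyl malonate and a dioxinone; heating the two partners builds ring B on the ring A oxygen ([4+2], then loss of CO2), and BCl3 removes the three benzyl groups.
5. Stereochemistry: the target has no stereocentre and no stereogenic double bond; the only stereo-elements on the way (racemic 13, E/Z 14, racemic 22) are transient.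

Key step: step 10

Remark: direct chlorination of 3,5-dioxygenated benzoates goes ortho to the ester, and an alkyllithium would attack the ring A methyl ester; the route therefore places chlorine by a Sandmeyer reaction and forms the ynol ether with a lithium amide.

**Route**

Step 1
Reactants: 1 methyl 4-amino-3-methoxybenzoate
Product: 2 methyl 4-amino-3-bromo-5-methoxybenzoate
Conditions: NBS (1.05 equiv), MeCN, 0 °C → rt
Reagents that add atoms: N-bromosuccinimide, O=C1CCC(=O)N1Br
Why: Electrophilic aromatic bromination is directed by the amino group to its only free ortho position, the para position being taken by the ester.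

Step 2
Reactants: 2 methyl 4-amino-3-bromo-5-methoxybenzoate
Product: 4 methyl 3-bromo-4-chloro-5-methoxybenzoate, via arenediazonium chloride 3 (not isolated)
Conditions: t-BuONO (1.5 equiv), CuCl2 (1.2 equiv), MeCN, 0 → 60 °C
Reagents that add atoms: copper dichloride, Cl[Cu]Cl
Why: A non-aqueous Sandmeyer reaction puts chlorine on the carbon that carried nitrogen, between OMe and Br, and consumes the diazonium ion as it forms, so chloride does not displace the ortho bromine.

Step 3
Reactants: 4 methyl 3-bromo-4-chloro-5-methoxybenzoate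
Product: 6 4-chloro-3-hydroxy-5-methoxybenzoic acid, via potassium 3-bromo-4-chloro-5-methoxybenzoate 5 (not isolated)
Conditions: CuI (10 mol %), 1,10-phenanthroline (20 mol %), KOH (6 equiv), DMSO/H2O 1:1, 100 °C; then aq. HCl
Reagents that add atoms: potassium hydroxide, [K+].[OH-]
Why: Copper-catalysed Ullmann-type hydroxylation of aryl bromides with hydroxide is selective for C–Br over the flanked C–Cl bond, and the same hydroxide saponifies the ester to the free acid wanted for the next step.

Step 4
Reactants: 6 4-chloro-3-hydroxy-5-methoxybenzoic acid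
Product: 9 methyl 4-chloro-2,5-dihydroxy-3-methoxybenzoate, via aryl sulfate 7 (not isolated), via 4-chloro-2,5-dihydroxy-3-methoxybenzoic acid 8 (not isolated)
Conditions: K2S2O8 (1.1 equiv), 10 % aq. NaOH, 0 °C → rt; acidify (H2SO4), extract unreacted 6, evaporate the aqueous phase; MeOH, conc. H2SO4, reflux, N2
Reagents that add atoms: potassium peroxodisulfate, [K+].[K+].[O-]S(=O)(=O)OOS(=O)(=O)[O-]; methanol, CO
Why: In the Elbs persulfate oxidation the phenoxide attacks peroxodisulfate through its para carbon (the future C2), the reaction that turns hydroxybenzoic acids into gentisic acid, and hot methanolic acid then cleaves the aryl sulfate and esterifies the acid (Fischer esterification).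

Step 5
Reactants: 9 methyl 4-chloro-2,5-dihydroxy-3-methoxybenzoate
Product: 10 methyl 5-(benzyloxy)-4-chloro-2-hydroxy-3-methoxybenzoate
Conditions: BnBr (1.05 equiv), K2CO3 (1.1 equiv), acetone, rt → 40 °C, N2
Reagents that add atoms: benzyl bromide, BrCc1ccccc1
Why: Williamson etherification should take the C5 hydroxyl, which is the more acidic one (ortho chlorine) and unhindered, whereas the C2 hydroxyl is hydrogen-bonded to the ester carbonyl and flanked on both sides, as in the selective 5-O-alkylation of gentisates.

Step 6
Reactants: 10 methyl 5-(benzyloxy)-4-chloro-2-hydroxy-3-methoxybenzoate; 11 vinyl acetate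
Product: 12 methyl 5-(benzyloxy)-4-chloro-2-(ethenyloxy)-3-methoxybenzoate
Conditions: [Ir(cod)Cl]2 (2 mol %), Na2CO3 (0.6 equiv), vinyl acetate (3 equiv), toluene, 100 °C
Reagents that add atoms: none
Why: Iridium-catalysed transfer vinylation of phenols with vinyl acetate (addition of the iridium aryloxide to the vinyl ester, then β-acetate elimination) runs under weakly basic, ester-compatible conditions and needs no alkylating agent at the crowded oxygen.

Step 7
Reactants: 12 methyl 5-(benzyloxy)-4-chloro-2-(ethenyloxy)-3-methoxybenzoate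
Product: 15 methyl 5-(benzyloxy)-4-chloro-2-(ethynyloxy)-3-methoxybenzoate, via dibromide 13 (not isolated), via bromovinyl ether 14 (not isolated)
Conditions: Br2 (1.0 equiv), CH2Cl2, −78 °C; i-Pr2NEt (1.5 equiv), → rt; filter (pentane), THF; LiN(i-Pr)2 (2.6 equiv), −78 °C; H2O, −78 °C
Reagents that add atoms: none
Why: This is the classical vinyl ether to alkynyl ether sequence (bromine addition, amine-induced loss of HBr from the α-bromo ether, amide-base dehydrobromination of the β-bromovinyl ether), run with a hindered lithium amide at −78 °C so that the methyl ester is not attacked.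

Step 8
Reactants: 16 dibenzyl malonate; 17 2,2,6-trimethyl-4H-1,3-dioxin-4-one
Product: 20 benzyl 4-hydroxy-6-methyl-2-oxo-2H-pyran-3-carboxylate, via acetylketene 18 (not isolated), via dibenzyl acetoacetylmalonate 19 (not isolated)
Conditions: NaH (1.05 equiv), THF, 0 °C; 17 (1.2 equiv), toluene, 110 °C; then aq. HCl
Reagents that add atoms: none
Why: Thermal retro-[4+2] of the dioxinone releases acetylketene, which C-acylates the sodium malonate, and the tricarbonyl compound lactonises through its ketone enol oxygen onto one benzyl ester, the known diketene–malonate route to 3-alkoxycarbonyl-4-hydroxy-6-methyl-2-pyrones.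

Step 9
Reactants: 20 benzyl 4-hydroxy-6-methyl-2-oxo-2H-pyran-3-carboxylate
Product: 21 benzyl 4-(benzyloxy)-6-methyl-2-oxo-2H-pyran-3-carboxylate
Conditions: BnOH (1.2 equiv), PPh3 (1.3 equiv), diisopropyl azodicarboxylate (1.3 equiv), THF, 0 °C → rt
Reagents that add atoms: benzyl alcohol, OCc1ccccc1
Why: Mitsunobu O-alkylation of the acidic 4-hydroxy-2-pyrone should give the 4-benzyl ether without the C3- or O2-alkylation that benzyl halides and base can cause, and it removes the acidic proton that would destroy the ynol ether.

Step 10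
Reactants: 15 methyl 5-(benzyloxy)-4-chloro-2-(ethynyloxy)-3-methoxybenzoate; 21 benzyl 4-(benzyloxy)-6-methyl-2-oxo-2H-pyran-3-carboxylate
Product: 23 benzyl 2-(benzyloxy)-6-[4-(benzyloxy)-3-chloro-2-methoxy-6-(methoxycarbonyl)phenoxy]-4-methylbenzoate, via bridged lactone 22 (not isolated)
Conditions: 21 (1.5 equiv), 2,6-di-tert-butyl-4-methylphenol (5 mol %), mesitylene (1 M), 140 °C, sealed tube, base-washed glass
Reagents that add atoms: none
Why: Proposed new method: the electron-rich O–C≡C–H π bond of 15 should add thermally in an inverse-electron-demand [4+2] cycloaddition across C3 and C6 of pyrone 21, whose diene is made electron-poor by the lactone and ester carbonyls, and the bridged lactone 22 should expel CO2 by retro-[4+2] at the same temperature to give arene 23 directly. The closest known reaction type is the aryl annulation of 3-alkoxycarbonyl-2-pyrones with ketene acetals, enol ethers and ynamines with loss of CO2; a terminal aryl ynol ether and a 4-alkoxy pyrone are the untested extension. Ring B closes in one intermolecular two-bond [4+2] annulation (C1'–C6' and C2'–C3' formed on the C3–C6 diene termini) followed by aromatisation through CO2 extrusion, with no separate cyclisation step. No stereocentre is created in 23, since the two bridgehead centres of racemic 22 vanish on aromatisation. The step needs one orientation: the nucleophilic C–H carbon of the ynol ether must bond to C6 of the pyrone (methyl-bearing, vinylogous to both carbonyls) so that the aryloxy carbon ends on C3 next to the ester, and the polarisation of both partners should secure this while the 4-benzyloxy donor only lowers the rate. Both ortho positions of the ring A oxygen are substituted and the alkyne carries neither a leaving group nor a β-hydrogen, so sigmatropic or retro-ene loss of the ynol ether and loss of the aryloxy group are closed off.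

Step 11
Reactants: 23 benzyl 2-(benzyloxy)-6-[4-(benzyloxy)-3-chloro-2-methoxy-6-(methoxycarbonyl)phenoxy]-4-methylbenzoate
Product: 24 2-[3-chloro-4-hydroxy-2-methoxy-6-(methoxycarbonyl)phenoxy]-6-hydroxy-4-methylbenzoic acid (CNP0130950.0)
Conditions: BCl3 (6 equiv), C6HMe5 (10 equiv), CH2Cl2, −78 → 0 °C; MeOH quench
Reagents that add atoms: none
Why: Lewis-acid debenzylation with pentamethylbenzene as cation trap cleaves both aryl benzyl ethers and the benzyl ester by O–benzyl fission, while the methyl ester, the non-chelated C3 methyl ether, the diaryl ether and the aryl chloride (which hydrogenolysis would endanger) should stay intact.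

**Compound list**

1 | methyl 4-amino-3-methoxybenzoate | COC(=O)c1ccc(N)c(OC)c1 | starting material
2 | methyl 4-amino-3-bromo-5-methoxybenzoate | COC(=O)c1cc(Br)c(N)c(OC)c1 | intermediate
3 | 2-bromo-6-methoxy-4-(methoxycarbonyl)benzenediazonium chloride | COC(=O)c1cc(Br)c([N+]#N)c(OC)c1.[Cl-] | intermediate
4 | methyl 3-bromo-4-chloro-5-methoxybenzoate | COC(=O)c1cc(Br)c(Cl)c(OC)c1 | intermediate
5 | potassium 3-bromo-4-chloro-5-methoxybenzoate | COc1cc(cc(Br)c1Cl)C(=O)[O-].[K+] | intermediate
6 | 4-chloro-3-hydroxy-5-methoxybenzoic acid | COc1cc(cc(O)c1Cl)C(=O)O | intermediate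
7 | 4-chloro-5-hydroxy-3-methoxy-2-(sulfooxy)benzoic acid (formed as its alkali salt) | COc1c(Cl)c(O)cc(C(=O)O)c1OS(=O)(=O)O | intermediate
8 | 4-chloro-2,5-dihydroxy-3-methoxybenzoic acid | COc1c(Cl)c(O)cc(C(=O)O)c1O | intermediate
9 | methyl 4-chloro-2,5-dihydroxy-3-methoxybenzoate | COC(=O)c1cc(O)c(Cl)c(OC)c1O | intermediate
10 | methyl 5-(benzyloxy)-4-chloro-2-hydroxy-3-methoxybenzoate | COC(=O)c1cc(OCc2ccccc2)c(Cl)c(OC)c1O | intermediate
11 | vinyl acetate | CC(=O)OC=C | starting material
12 | methyl 5-(benzyloxy)-4-chloro-2-(ethenyloxy)-3-methoxybenzoate | COC(=O)c1cc(OCc2ccccc2)c(Cl)c(OC)c1OC=C | intermediate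
13 | methyl 5-(benzyloxy)-4-chloro-2-(1,2-dibromoethoxy)-3-methoxybenzoate (racemic) | COC(=O)c1cc(OCc2ccccc2)c(Cl)c(OC)c1OC(Br)CBr | intermediate
14 | methyl 5-(benzyloxy)-2-[(2-bromoethenyl)oxy]-4-chloro-3-methoxybenzoate (E/Z mixture) | COC(=O)c1cc(OCc2ccccc2)c(Cl)c(OC)c1OC=CBr | intermediate
15 | methyl 5-(benzyloxy)-4-chloro-2-(ethynyloxy)-3-methoxybenzoate | COC(=O)c1cc(OCc2ccccc2)c(Cl)c(OC)c1OC#C | intermediate
16 | dibenzyl malonate | O=C(CC(=O)OCc1ccccc1)OCc1ccccc1 | starting material
17 | 2,2,6-trimethyl-4H-1,3-dioxin-4-one | CC1=CC(=O)OC(C)(C)O1 | starting material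
18 | acetylketene (3-oxobuta-1-en-1-one) | CC(=O)C=C=O | intermediate
19 | dibenzyl 2-(3-oxobutanoyl)propanedioate (formed as its sodium enolate) | CC(=O)CC(=O)C(C(=O)OCc1ccccc1)C(=O)OCc1ccccc1 | intermediate
20 | benzyl 4-hydroxy-6-methyl-2-oxo-2H-pyran-3-carboxylate | CC1=CC(O)=C(C(=O)OCc2ccccc2)C(=O)O1 | intermediate
21 | benzyl 4-(benzyloxy)-6-methyl-2-oxo-2H-pyran-3-carboxylate | CC1=CC(OCc2ccccc2)=C(C(=O)OCc2ccccc2)C(=O)O1 | intermediate
22 | benzyl 8-(benzyloxy)-5-[4-(benzyloxy)-3-chloro-2-methoxy-6-(methoxycarbonyl)phenoxy]-1-methyl-3-oxo-2-oxabicyclo[2.2.2]octa-5,7-diene-4-carboxylate (racemic) | CC12OC(=O)C(C(=O)OCc3ccccc3)(C(OCc3ccccc3)=C1)C(Oc4c(OC)c(Cl)c(OCc5ccccc5)cc4C(=O)OC)=C2 | intermediate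
23 | benzyl 2-(benzyloxy)-6-[4-(benzyloxy)-3-chloro-2-methoxy-6-(methoxycarbonyl)phenoxy]-4-methylbenzoate | COC(=O)c1cc(OCc2ccccc2)c(Cl)c(OC)c1Oc1cc(C)cc(OCc2ccccc2)c1C(=O)OCc1ccccc1 | intermediate
24 | 2-[3-chloro-4-hydroxy-2-methoxy-6-(methoxycarbonyl)phenoxy]-6-hydroxy-4-methylbenzoic acid | COC(=O)c1cc(O)c(Cl)c(OC)c1Oc1cc(C)cc(O)c1C(=O)O | target

**Step count and risks**

Total step count: 11. Longest linear sequence: 9 (steps 1–7, 10, 11); steps 8 and 9 form the two-step pyrone branch.

Steps most likely to fail:

Step 10. The donor-substituted pyrone may react more slowly than the ynol ether oligomerises or is hydrated by traces of acid at 140 °C, and part of the cycloaddition may take the reverse orientation. The fallback makes the C1'–O bond by known cross-coupling instead of building ring B; it sets out from phenol 10 and comes back at 23. Commercial 2,6-dihydroxy-4-methylbenzoic acid is benzylated at the carboxyl and one hydroxyl (BnBr, K2CO3, DMF) to benzyl 2-(benzyloxy)-6-hydroxy-4-methylbenzoate F1. The remaining chelated phenol is converted with Tf2O and pyridine into benzyl 2-(benzyloxy)-4-methyl-6-{[(trifluoromethyl)sulfonyl]oxy}benzoate F2. Palladium-catalysed C–O coupling of F2 with 10 (Pd(OAc)2, 2-(di-tert-butylphosphino)-2',4',6'-triisopropylbiphenyl, K3PO4, toluene, 100 °C) should give 23.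

Step 4. Persulfate may attack only sluggishly at a para carbon flanked by carboxylate and methoxy, with ortho-sulfation and over-oxidation eroding the conversion. The fallback sets out from 6 and comes back at 9. Fischer esterification (MeOH, H2SO4) gives methyl 4-chloro-3-hydroxy-5-methoxybenzoate F3. Oxidation with (KSO3)2NO in buffered aqueous acetone (KH2PO4) takes the phenol to the para-quinone methyl 4-chloro-5-methoxy-3,6-dioxocyclohexa-1,4-diene-1-carboxylate F4. Reduction with Na2S2O4 (water/EtOAc) gives the hydroquinone 9.

Step 7. The amide base or the lithium acetylide may add to the methyl ester, the E-bromoalkene may eliminate incompletely, and the ynol ether may be lost on work-up. The fallback uses the dichlorovinyl ether route with the carboxyl parked as its lithium salt; it sets out from 10 and comes back at 15. Trichloroethylene with K2CO3 in DMF at 70 °C gives methyl 5-(benzyloxy)-4-chloro-2-{[(E)-1,2-dichloroethenyl]oxy}-3-methoxybenzoate F5, and LiOH in THF/H2O gives 5-(benzyloxy)-4-chloro-2-{[(E)-1,2-dichloroethenyl]oxy}-3-methoxybenzoic acid F6. n-BuLi (3.3 equiv, THF, −78 → −40 °C), which the lithium carboxylate tolerates, followed by a quench into cold aqueous NaHCO3, gives lithium 5-(benzyloxy)-4-chloro-2-(ethynyloxy)-3-methoxybenzoate F7. This salt is never acidified, because a free acid would add to the ynol ether; MeI with K2CO3 in DMF then gives 15.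

**Further compounds**

F1 | step 10 | benzyl 2-(benzyloxy)-6-hydroxy-4-methylbenzoate | Cc1cc(O)c(C(=O)OCc2ccccc2)c(OCc2ccccc2)c1
F2 | step 10 | benzyl 2-(benzyloxy)-4-methyl-6-{[(trifluoromethyl)sulfonyl]oxy}benzoate | Cc1cc(OCc2ccccc2)c(C(=O)OCc2ccccc2)c(OS(=O)(=O)C(F)(F)F)c1
F3 | step 4 | methyl 4-chloro-3-hydroxy-5-methoxybenzoate | COC(=O)c1cc(O)c(Cl)c(OC)c1
F4 | step 4 | methyl 4-chloro-5-methoxy-3,6-dioxocyclohexa-1,4-diene-1-carboxylate | COC(=O)C1=CC(=O)C(Cl)=C(OC)C1=O
F5 | step 7 | methyl 5-(benzyloxy)-4-chloro-2-{[(E)-1,2-dichloroethenyl]oxy}-3-methoxybenzoate | COC(=O)c1cc(OCc2ccccc2)c(Cl)c(OC)c1O/C(Cl)=C\Cl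
F6 | step 7 | 5-(benzyloxy)-4-chloro-2-{[(E)-1,2-dichloroethenyl]oxy}-3-methoxybenzoic acid | OC(=O)c1cc(OCc2ccccc2)c(Cl)c(OC)c1O/C(Cl)=C\Cl
F7 | step 7 | lithium 5-(benzyloxy)-4-chloro-2-(ethynyloxy)-3-methoxybenzoate | [Li+].[O-]C(=O)c1cc(OCc2ccccc2)c(Cl)c(OC)c1OC#C
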